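If a flask loses electrophile by more than one route, ask first what share of the electrophile lost turns up as target, since the target amount is that share summed over the loss.

| flask | electrophile | nucleophile | protic impurity | temperature | remark | time |
|---|---|---|---|---|---|---|
| eta | 0.20 M | 0.19 M | 0.059 M | −20 °C | run made earlier |  |
| theta | 0.20 M | 0.19 M | 0.12 M | 15 °C | run made earlier |  |
| epsilon | 0.20 M | 0.19 M | 0.32 M | −20 °C | run made earlier |  |
| alpha | 0.14 M | 0.19 M | 0.20 M | 15 °C | run made earlier |  |
| elm | 0.20 M | 0.600 M | 0.200 M | 5 °C |  | 8.0 h |
| cedar | 0.20 M | 0.190 M | 0.200 M | 5 °C |  | 8.0 h |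
| birch | 0.20 M | 0.190 M | 0.100 M | 20 °C |  | 8.0 h |
| alder | 0.20 M | 0.400 M | 0.200 M | 45 °C |  | 8.0 h |
| ash | 0.30 M | 0.190 M | 0.0600 M | −15 °C |  | 8.0 h |
| maple | 0.050 M | 0.800 M | 0.300 M | 5 °C |  | 8.0 h |

| run | time / h | target / % | electrophile / % |
|---|---|---|---|
| eta | 3.00 | 4.1 | 94.0 |
| eta | 5.00 | 6.7 | 90.1 |
| eta | 8.00 | 9.2 | 85.2 |
| eta | 10.0 | 11.5 | 81.8 |
| eta | 15.0 | 15.4 | 75.1 |
| theta | 0.200 | 5.4 | 85.8 |
| theta | 0.417 | 10.2 | 73.5 |
| theta | 0.667 | 14.0 | 64.1 |
| theta | 1.33 | 21.9 | 45.0 |
| theta | 2.50 | 27.7 | 28.2 |
| epsilon | 1.00 | 1.4 | 96.4 |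
| epsilon | 3.00 | 3.7 | 91.4 |
| epsilon | 6.00 | 7.4 | 83.5 |
| epsilon | 10.0 | 11.1 | 75.1 |
| epsilon | 15.0 | 14.6 | 66.2 |
| alpha | 0.200 | 5.6 | 85.4 |
| alpha | 0.417 | 10.8 | 73.1 |
| alpha | 0.667 | 14.6 | 61.1 |
| alpha | 1.33 | 22.7 | 41.9 |
| alpha | 2.50 | 29.8 | 23.1 |

(scatter of a reading: 0.3 percentage points)

- a reading or a percentage of target counts all its forms, free or not

* all flasks from highest to lowest amount of target, in percent of the electrophile charged, at 8.0 h (elm / cedar / birch / alder / ash / maple)
* the amount of target, in percent of the electrophile charged of the flask you put first, at 8.0 h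
* the amount of target, in percent of the electrophile charged of the flask you put last, at 8.0 h

*What do the readings give you first?* Electrophile lost exceeds target. At its first reading, theta has lost 14.2% and holds 5.4% of target. So r, the electrophile lost elsewhere per target made, is 1.63. In alpha, r is 1.61.

*What feeds r?* Eta and epsilon differ in protic impurity, and at similar conversion r goes from 0.609 to 1.23, so impurity feeds one side route. Eta's r is too large for its small impurity charge, so I let electrophile feed a second route.

*Write that down.* Let H, A and B be the molar concentrations of impurity, electrophile and nucleophile. I take r = (aH + bA)/B, where a and b are the side routes' rate constants relative to the target route. Theta and alpha, both at 15 °C, give two equations: a = 0.764 and b = 1.09, both readings with their scatter.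

*Nucleophile stood at 0.19 M in each run. Why divide by B?* That is a bet, not a reading. I assume that the target route needs nucleophile and that the side routes do not.

*Then what is your quantity?* The target share S = B/(B + aH + bA), the instantaneous selectivity, taken at the charges with the a and b read at 15 °C. For maple it is 73.8%, and this target share is what I carry. Elm gets 61.8%, alder 51.9%, birch 39.2% and cedar 33.9%.

*But a and b belong to one temperature.* Yes. Cold epsilon shows a share of 44.8% despite its larger impurity charge, against 38.0% in theta, so I take it that warming lowers S. I expect alder below its figure.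

*Your order?* Maple, elm, alder, birch, cedar, then ash. For the first of these I read S as the target amount, which is my assumption that their electrophile is mostly used by the asked time. Ash is cold at −15 °C, and eta held 9.2% at 8.00 h. I commit to maple near 73.8% and ash a little above eta's figure.

The forecast had elm > maple > cedar > birch > alder > ash, with 48% first and 14% last, holding that “At 15 °C, target is a constant ~39% of loss”.

The flasks give maple > elm > alder > birch > cedar > ash, with 77.0% first and 12.6% last.

    electrophile + nucleophile → acid set free + target (k = 0.750 L mol⁻¹ h⁻¹, Ea = 54.0 kJ mol⁻¹)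
    crystals ⇌ target, rate k2*(cs2 - [target]) while solid is left; crystals form when [target] > cs2 (solubility = 6.10 mM, k = 7.10 h⁻¹)
    electrophile + protic impurity → quenched substrate (k = 0.520 L mol⁻¹ h⁻¹, Ea = 63.0 kJ mol⁻¹)
    nucleophile + acid set free ⇌ protonated nucleophile, settled at all times (K = 2000 L mol⁻¹, ΔH = −20.0 kJ mol⁻¹)
    2 electrophile → homo dimer (k = 0.300 L mol⁻¹ h⁻¹, Ea = 69.0 kJ mol⁻¹)
    (constants at 5 °C)

Maple's balance of electrophile, the limiting reagent, reads 77.0% target, 20.7% quenched substrate, 1.99% in homo dimer and 0.345% unreacted. The carried share 73.8%, reckoned at the charges with the a and b of 15 °C, lay 3.2 percentage points under the target found in maple. The impurity route is the main reason maple stops where it does: the same flask without that route gives 96.2%. In elm, with 3.67% of its electrophile unreacted, the carried share 61.8% stands against 66.9%.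

(The data stem from a simulated flask for an exercise; the scatter is artificial.)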